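The route rests on excising the lactone carbonyl C2 from pyranone ring B. What remains, O1–C8a–C4a–C4=C3, is an (E)-2-alkenylphenol. Its C3–H bond lies cis to the arene, within reach of a metal held on O1. The key step exploits this feature: phenol-directed oxidative carbonylation inserts CO, forms C2–C3 and C2–O1, and closes ring B in one (5+1) operation. No carbanion or radical arises next to the C2'–C3' oxirane. The precursor already carries both oxiranes, the C6 1,1-dimethylallyl group and a silylated O7. It comes from cross-metathesis of a nerol-derived allyl bis-epoxide with a 2-vinylphenol.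

Key step: step 9

Remarks on the chemistry
- Locants: coumarin numbering (O1, C2 to C8a) is used for rings A and B. Primed numbers C1' to C8' are used for the chain, starting at the CH2 on C3.
- The target is (2'S,3'R,6'R), with C1' and C4' cis on the C2'–C3' oxirane. The rank order at C2' (O > C3' > C1' > H) is the same for CH2OH, CH2OTf, CH2–vinyl and CH2–coumarin, so the descriptors stay constant along the route.
- Assumption: the nerol used is free of geraniol (purified if necessary), because any E isomer would end up as the trans-oxirane diastereomer.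
- O7 is carried as a triisopropylsilyl ether. It has to survive an ylide, warm aqueous phosphate and an oxidative metal medium, and still leave with buffered fluoride.

Step 1
Reactants: 1 nerol, (2Z)-3,7-dimethylocta-2,6-dien-1-ol
Product: 2 (2S,3R)-2,3-epoxynerol, [(2S,3R)-3-methyl-3-(4-methylpent-3-en-1-yl)oxiran-2-yl]methanol (CH2OH and the C4 chain cis)
Conditions: Ti(OiPr)4 (10 mol %), diethyl L-(+)-tartrate (12 mol %), anhydrous t-BuOOH (2 equiv), 4 Å molecular sieves, CH2Cl2, −20 °C; NaOH–brine work-up at 0 °C
Reagents that add atoms: tert-butyl hydroperoxide, CC(C)(C)OO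
Why: Katsuki–Sharpless asymmetric epoxidation, in which the titanium tartrate complex binds the allylic hydroxyl so that only the C2=C3 olefin reacts, the L-(+)-tartrate should deliver oxygen to the face that makes C2 S, and stereospecific syn addition turns the Z geometry into the cis oxirane (C3 R).

Step 2
Reactants: 2 (2S,3R)-2,3-epoxynerol
Product: 3 (2S,3R,6R)-2,3:6,7-diepoxy alcohol, [(2S,3R)-3-{2-[(2R)-3,3-dimethyloxiran-2-yl]ethyl}-3-methyloxiran-2-yl]methanol
Conditions: 1,2:4,5-di-O-isopropylidene-β-D-erythro-2,3-hexodiulo-2,6-pyranose (D-fructose-derived ketone, 30 mol %), KHSO5 (1.4 equiv), K2CO3, Bu4NHSO4 (cat.), Na2B4O7 buffer (pH about 10.5), MeCN–CH2(OMe)2–H2O, 0 °C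
Reagents that add atoms: potassium peroxymonosulfate KHSO5, [K+].[O-]S(=O)(=O)OO
Why: Shi asymmetric epoxidation, in which the chiral dioxirane formed in situ attacks the remaining electron-rich trisubstituted olefin through a spiro transition state that should make C6 R under reagent control, the buffered cold medium leaves the first oxirane intact, and any material of the wrong C2/C3 series becomes a diastereomer that can be removed by chromatography.

Step 3
Reactants: 3 (2S,3R,6R)-2,3:6,7-diepoxy alcohol
Product: 4 bis-epoxy primary triflate, [(2S,3R)-3-{2-[(2R)-3,3-dimethyloxiran-2-yl]ethyl}-3-methyloxiran-2-yl]methyl trifluoromethanesulfonate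
Conditions: Tf2O (1.1 equiv), 2,6-lutidine (1.5 equiv), CH2Cl2, −78 °C; cold NaHCO3 wash, concentrated cold, used at once
Reagents that add atoms: trifluoromethanesulfonic anhydride, O=S(=O)(OS(=O)(=O)C(F)(F)F)C(F)(F)F
Why: Ordinary O-sulfonylation of a primary alcohol, in which the hindered pyridine base takes up TfOH without attacking the product, no stereocentre is involved, and low temperature with immediate use prevents ionisation or oxirane participation.

Step 4
Reactants: 4 bis-epoxy primary triflate; 5 vinylmagnesium bromide
Product: 6 allyl bis-epoxide (fragment 1), (2S,3R)-3-{2-[(2R)-3,3-dimethyloxiran-2-yl]ethyl}-3-methyl-2-(prop-2-en-1-yl)oxirane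
Conditions: 5 (2 equiv, THF), CuI (15 mol %), Et2O, −78 to −40 °C; NH4Cl–NH3 quench (pH 8)
Reagents that add atoms: none
Why: Copper-catalysed coupling of a Grignard reagent with a primary alkyl triflate (SN2 displacement by a vinylcuprate), which at low temperature should be much faster than attack on either trisubstituted oxirane, so C2', C3' and C6' are untouched.

Step 5
Reactants: 7 5-bromo-2,4-dihydroxybenzaldehyde
Product: 8 5-bromo-2-hydroxy-4-(triisopropylsilyloxy)benzaldehyde
Conditions: i-Pr3SiCl (1.05 equiv), imidazole (2 equiv), CH2Cl2–DMF, 0 °C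
Reagents that add atoms: triisopropylsilyl chloride, CC(C)[Si](Cl)(C(C)C)C(C)C
Why: Regioselective phenol silylation, in which the 2-OH is locked in a hydrogen bond to the aldehyde while the 4-OH (para to CHO, ortho to Br) is the more acidic and accessible one, so one equivalent of the bulky chlorosilane should take only O4.

Step 6
Reactants: 8 5-bromo-2-hydroxy-4-(triisopropylsilyloxy)benzaldehyde
Product: 9 4-bromo-2-ethenyl-5-(triisopropylsilyloxy)phenol
Conditions: MePPh3Br (2.4 equiv), KOt-Bu (2.3 equiv), THF, 0 °C to rt; pH 7 phosphate quench, BHT (trace) on storage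
Reagents that add atoms: methyltriphenylphosphonium bromide, C[P+](c1ccccc1)(c1ccccc1)c1ccccc1.[Br-]
Why: Wittig methylenation of a salicylaldehyde, in which the first equivalent of ylide only deprotonates the phenol and the second converts CHO into the vinyl group, which also removes the carbonyl that an allylboronate would otherwise attack in the following step.

Step 7
Reactants: 9 4-bromo-2-ethenyl-5-(triisopropylsilyloxy)phenol; 10 3,3-dimethylallylboronic acid pinacol ester
Product: 11 2-ethenyl-4-(2-methylbut-3-en-2-yl)-5-(triisopropylsilyloxy)phenol (fragment 2)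
Conditions: 10 (1.5 equiv), Pd(OAc)2 (3 mol %), 2-di-tert-butylphosphino-2',4',6'-triisopropylbiphenyl (6 mol %), K3PO4 (3 equiv), degassed MeCN–H2O, 60 °C
Reagents that add atoms: none
Why: Branched (γ-selective) Suzuki–Miyaura coupling of a 3,3-disubstituted allylboronate, in which SE2' transmetalation places palladium on the tertiary carbon and the bulky electron-rich biarylphosphine should force reductive elimination before σ–π–σ isomerisation to the primary allyl complex, giving the aryl–quaternary carbon bond without creating a stereocentre.

Step 8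
Reactants: 6 allyl bis-epoxide (fragment 1); 11 2-ethenyl-4-(2-methylbut-3-en-2-yl)-5-(triisopropylsilyloxy)phenol (fragment 2)
Product: 12 (E)-2-alkenylphenol, 2-[(1E)-3-{(2S,3R)-3-[2-((2R)-3,3-dimethyloxiran-2-yl)ethyl]-3-methyloxiran-2-yl}prop-1-en-1-yl]-4-(2-methylbut-3-en-2-yl)-5-(triisopropylsilyloxy)phenol
Conditions: 11 (1.5 equiv, excess recovered), RuCl2(H2IMes)(=CHC6H4-2-OiPr) (second-generation Hoveyda–Grubbs catalyst, 5 mol %), 1,4-benzoquinone (10 mol %), CH2Cl2, 40 °C, argon purge
Reagents that add atoms: none
Why: Olefin cross-metathesis of an unhindered terminal alkene with a styrene, in which ethene is lost, the styrenyl product should form as the E alkene, the vinyl group on the quaternary carbon beside the silyloxy group reacts far more slowly and should stay a spectator, benzoquinone suppresses ruthenium hydride double-bond migration, and the neutral medium spares oxiranes, phenol and silyl ether.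

Step 9
Reactants: 12 (E)-2-alkenylphenol; 13 carbon monoxide
Product: 14 7-O-silyl coumarin, 3-{[(2S,3R)-3-{2-[(2R)-3,3-dimethyloxiran-2-yl]ethyl}-3-methyloxiran-2-yl]methyl}-6-(2-methylbut-3-en-2-yl)-7-(triisopropylsilyloxy)-2H-chromen-2-one
Conditions: CO (1 atm, balloon), (C5Me5)Co(CO)I2 (10 mol %), Cu(OAc)2 (30 mol %), Ag2CO3 (1.5 equiv), 4 Å molecular sieves, ClCH2CH2Cl, 30 °C
Reagents that add atoms: none
Why: Exchange of iodide for acetate gives a pentamethylcyclopentadienyl complex of trivalent cobalt that binds O1 as phenoxide, and acetate-assisted concerted metalation–deprotonation then cleaves the C3–H bond, held cis to the arene by the E geometry, to give a six-membered oxacobaltacycle (O1, C8a, C4a, C4, C3, Co). CO inserts into the Co–C3 bond and C2–O1 reductive elimination releases the lactone, the monovalent cobalt left behind being reoxidised by Ag2CO3 with Cu(OAc)2 as acetate source and electron relay. The closest known reaction type is the oxidative cyclocarbonylation of 2-alkenylphenols to coumarins under pentamethylcyclopentadienyl cobalt or rhodium catalysis, applied here to a β-alkyl E alkene that carries two oxiranes. Ring B closes as a (5+1) annulation whose last bond is acyl C2–O1, and C3=C4 becomes endocyclic with C4a and C2 cis because C2 takes the place of the hydrogen that was cis to the arene. No stereocentre is created, and C2', C3' and C6' are not touched. Site selectivity for C3–H over arene C–H, allylic C1'–H and the hindered vinyl group is secured by chelation to the only free phenol (O7 is silylated), while carbonate buffering, sieves and 30 °C keep acetic acid and Lewis-acidic metal salts from opening the oxiranes.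

Step 10
Reactants: 14 7-O-silyl coumarin
Product: 15 target CNP0292491.1, 3-{[(2S,3R)-3-{2-[(2R)-3,3-dimethyloxiran-2-yl]ethyl}-3-methyloxiran-2-yl]methyl}-7-hydroxy-6-(2-methylbut-3-en-2-yl)-2H-chromen-2-one
Conditions: Bu4NF (1.2 equiv), AcOH (1.2 equiv), THF, 0 °C
Reagents that add atoms: none
Why: Fluoride-mediated cleavage of an aryl silyl ether, driven by Si–F bond formation and the good 7-oxycoumarin leaving group, with acetic acid buffering the phenoxide so that neither the lactone nor the oxiranes are attacked and no stereocentre is affected.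

Compound list
1 | nerol, (2Z)-3,7-dimethylocta-2,6-dien-1-ol | CC(C)=CCC/C(C)=C\CO | starting material
2 | (2S,3R)-2,3-epoxynerol | OC[C@@H]1O[C@]1(C)CCC=C(C)C | intermediate
3 | (2S,3R,6R)-2,3:6,7-diepoxy alcohol | OC[C@@H]1O[C@]1(C)CC[C@H]1OC1(C)C | intermediate
4 | bis-epoxy primary triflate | O=S(=O)(OC[C@@H]1O[C@]1(C)CC[C@H]1OC1(C)C)C(F)(F)F | intermediate
5 | vinylmagnesium bromide | C=C[Mg]Br | starting material
6 | allyl bis-epoxide (fragment 1) | C=CC[C@@H]1O[C@]1(C)CC[C@H]1OC1(C)C | intermediate
7 | 5-bromo-2,4-dihydroxybenzaldehyde | O=Cc1cc(Br)c(O)cc1O | starting material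
8 | 5-bromo-2-hydroxy-4-(triisopropylsilyloxy)benzaldehyde | O=Cc1cc(Br)c(O[Si](C(C)C)(C(C)C)C(C)C)cc1O | intermediate
9 | 4-bromo-2-ethenyl-5-(triisopropylsilyloxy)phenol | C=Cc1cc(Br)c(O[Si](C(C)C)(C(C)C)C(C)C)cc1O | intermediate
10 | 3,3-dimethylallylboronic acid pinacol ester | CC(C)=CCB1OC(C)(C)C(C)(C)O1 | starting material
11 | 2-ethenyl-4-(2-methylbut-3-en-2-yl)-5-(triisopropylsilyloxy)phenol (fragment 2) | C=Cc1cc(C(C)(C)C=C)c(O[Si](C(C)C)(C(C)C)C(C)C)cc1O | intermediate
12 | (E)-2-alkenylphenol with the complete (2'S,3'R,6'R) bis-epoxide chain | C=CC(C)(C)c1cc(/C=C/C[C@@H]2O[C@]2(C)CC[C@H]2OC2(C)C)c(O)cc1O[Si](C(C)C)(C(C)C)C(C)C | intermediate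
13 | carbon monoxide | [C-]#[O+] | starting material
14 | 7-O-triisopropylsilyl coumarin | C=CC(C)(C)c1cc2cc(C[C@@H]3O[C@]3(C)CC[C@H]3OC3(C)C)c(=O)oc2cc1O[Si](C(C)C)(C(C)C)C(C)C | intermediate
15 | CNP0292491.1 | C=CC(C)(C)c1cc2cc(C[C@@H]3O[C@]3(C)CC[C@H]3OC3(C)C)c(=O)oc2cc1O | target

Total step count: 10 (convergent: four steps to fragment 1, three to fragment 2, three after the union).
Longest linear sequence: 7 steps (steps 1 to 4, then 8 to 10).

Steps most likely to fail

Risk 1 (step 9).
- What may go wrong: metalation of the alkenyl C–H bond may be too slow for a β-alkyl-substituted alkene. Silver, copper or cationic cobalt species may also act as Lewis acids and open or rearrange the oxiranes before carbonylation is complete.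
- Fallback: ring B is closed by ring-closing metathesis, with C2 brought in as an ester carbon instead of CO. It sets out from 4 and 11 and returns at 14.
- The sodium salt of triethyl phosphonoacetate (NaH, THF, 0 °C) is alkylated with triflate 4 to give the alkylated phosphonoacetate F1.
- Horner–Wadsworth–Emmons methylenation with aqueous formaldehyde and K2CO3 at room temperature gives the ethyl 2-methylene ester F2.
- LiOH in THF–water gives the lithium 2-methylene carboxylate F3. It is dried and not acidified, so that the γ,δ-epoxy acid cannot lactonise.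
- Yamaguchi esterification (2,4,6-trichlorobenzoyl chloride, then 11, Et3N, 4-(dimethylamino)pyridine, toluene) gives the 2-vinylaryl acrylate F4.
- Ring-closing metathesis with RuCl2(H2IMes)(=CHC6H4-2-OiPr) in toluene at 60 to 80 °C forms C3=C4 with loss of ethene and delivers 14.

Risk 2 (step 8).
- What may go wrong: competing metathesis at the hindered vinyl group, self-metathesis of the allyl partner and double-bond migration may erode the union.
- Fallback: the order of bond formation is reversed, so that the metathesis runs before the second vinyl group exists. It sets out from 6 and 9 and returns at 12.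
- Cross-metathesis of 9 (in excess) with 6 under the same ruthenium carbene gives the bromo (E)-alkenylphenol F5.
- The branched-selective coupling with 10 (Pd(OAc)2, the same biarylphosphine, K3PO4, MeCN–H2O) is then carried out on F5. Its isolated, non-allylic oxiranes should tolerate aqueous phosphate and zerovalent palladium, and the product is 12.

Risk 3 (step 7).
- What may go wrong: σ–π–σ isomerisation may leak to the linear prenyl isomer. Oxidative addition into the electron-rich, ortho-hindered C–Br bond may be slow. Heck-type self-coupling through the styrene or partial loss of the silyl group may intervene.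
- Fallback: the quaternary carbon is defined by enolate arylation instead of allyl transfer. It sets out from 9 and returns at 11.
- Palladium-catalysed α-arylation of isobutyraldehyde with 9 (Pd(OAc)2, 2,2'-bis(diphenylphosphino)-1,1'-binaphthyl, Cs2CO3, dioxane, 80 °C) gives the aryl dimethylacetaldehyde F6.
- Wittig methylenation of this non-enolisable aldehyde (MePPh3Br, KOt-Bu, THF) gives 11 with no regiochemical ambiguity.

Further compounds
F1 | step 9 | alkylated phosphonoacetate, ethyl 2-(diethoxyphosphoryl)-3-[(2S,3R)-3-{2-[(2R)-3,3-dimethyloxiran-2-yl]ethyl}-3-methyloxiran-2-yl]propanoate (both epimers at C2) | CCOC(=O)C(C[C@@H]1O[C@]1(C)CC[C@H]1OC1(C)C)P(=O)(OCC)OCC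
F2 | step 9 | ethyl 2-methylene ester, ethyl 2-{[(2S,3R)-3-{2-[(2R)-3,3-dimethyloxiran-2-yl]ethyl}-3-methyloxiran-2-yl]methyl}prop-2-enoate | C=C(C[C@@H]1O[C@]1(C)CC[C@H]1OC1(C)C)C(=O)OCC
F3 | step 9 | lithium 2-methylene carboxylate, lithium salt of the acid of F2 | C=C(C[C@@H]1O[C@]1(C)CC[C@H]1OC1(C)C)C(=O)[O-].[Li+]
F4 | step 9 | 2-vinylaryl acrylate, ester of 11 with the acid of F3 | C=Cc1cc(C(C)(C)C=C)c(O[Si](C(C)C)(C(C)C)C(C)C)cc1OC(=O)C(=C)C[C@@H]1O[C@]1(C)CC[C@H]1OC1(C)C
F5 | step 8 | bromo (E)-alkenylphenol, 4-bromo-2-[(1E)-3-{(2S,3R)-3-[2-((2R)-3,3-dimethyloxiran-2-yl)ethyl]-3-methyloxiran-2-yl}prop-1-en-1-yl]-5-(triisopropylsilyloxy)phenol | Oc1cc(O[Si](C(C)C)(C(C)C)C(C)C)c(Br)cc1/C=C/C[C@@H]1O[C@]1(C)CC[C@H]1OC1(C)C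
F6 | step 7 | aryl dimethylacetaldehyde, 2-[5-ethenyl-4-hydroxy-2-(triisopropylsilyloxy)phenyl]-2-methylpropanal | C=Cc1cc(C(C)(C)C=O)c(O[Si](C(C)C)(C(C)C)C(C)C)cc1O
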